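**Retrosynthetic overview**

1. The route rests on the C8–C9–C10 segment of the ten-membered carbocycle (C1–C10): the acyloxy carbinol C8 and the oxirane carbon C10 are 1,3-dioxygenated across the C9 methylene. With C10 as a ketone this is an aldol, so the ring is opened at C8–C9 to the C9 bromoketone C8 aldehyde 39 (SmI2 Reformatsky closure).
2. After closure: C8–OH is acylated with acid 36, MeMgBr adds to C10 under chelation by the C1 PMB ether, the PMB group is removed, and the C10 alkoxide displaces a C1 mesylate with inversion (C1–C10 oxirane); desilylation ends the route.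
3. 39 comes from Stille coupling at C3–C4 of Z iodide lactone 19 with Z stannane 31, NBS bromination of the 2-methoxyallyl unit (C9–C10) and oxidation of C8–OH.
4. 19: iodoenal from but-2-yn-1-ol, HYTRA acetate aldol (C6), Fráter–Seebach alkylation (C7), lactonisation, enolate hydroxylation then chloromethylation (C11). 31: CBS reduction of an ynone (C1), ketal to enol ether, hydrozirconation.
5. Ring order: γ-lactone (step 8), ten-membered carbocycle (step 25), oxirane (step 29).

Key step: step 25

Remark: germacranolide numbering is used (carbocycle C1–C10, methyl on C4, lactone oxygen on C6, C11 carbinol, C12 lactone carbonyl, C13 chloromethyl, ester oxygen on C8); (S)-HYTRA 5 and ketal ester 21 are taken as purchasable, and the C11 epimer ratio from step 9 is immaterial because step 11 resets that centre.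

**Route**

Step 1
Reactants: 1 but-2-yn-1-ol
Product: 3 (2Z)-3-iodobut-2-en-1-ol, via cyclic vinylalanate 2 (not isolated)
Conditions: NaAlH2(OCH2CH2OMe)2, THF, 0 °C to rt; then I2, −78 °C
Reagents that add atoms: iodine, [I][I]
Why: Hydroxyl-directed trans-hydroalumination of the propargylic alcohol puts aluminium on C3 cis to the CH2O group and iodinolysis with retention should give the Z iodide, the future C4(Me)=C5 unit with the carbinol carbon as C6.

Step 2
Reactants: 3 (2Z)-3-iodobut-2-en-1-ol
Product: 4 (2Z)-3-iodobut-2-enal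
Conditions: MnO2, CH2Cl2, rt
Reagents that add atoms: none
Why: Allylic alcohol oxidation on MnO2 is neutral and should not isomerise the Z iodoalkene.

Step 3
Reactants: 4 (2Z)-3-iodobut-2-enal; 5 (1S)-2-hydroxy-1,2,2-triphenylethyl acetate [(S)-HYTRA]
Product: 7 (1S)-2-hydroxy-1,2,2-triphenylethyl (3S,4Z)-3-hydroxy-5-iodohex-4-enoate, via dilithium acetate enolate 6 (not isolated)
Conditions: LiN(iPr)2 (2.1 equiv), THF, −78 to 0 °C; then 4, THF/2-methylbutane, −105 °C
Reagents that add atoms: none
Why: Acetate aldol addition of the doubly deprotonated chiral acetate (HYTRA aldol): the S auxiliary should steer the enolate to the aldehyde face that gives the 3S carbinol (C6), as it does with simple aldehydes, and crystallisation of the adduct removes the minor diastereomer.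

Step 4
Reactants: 7 HYTRA ester adduct
Product: 8 methyl (3S,4Z)-3-hydroxy-5-iodohex-4-enoate
Conditions: K2CO3 (cat.), MeOH, 0 °C to rt
Reagents that add atoms: methanol, CO
Why: Carbonate-catalysed transesterification frees the methyl β-hydroxy ester and the recoverable triphenylethanediol without touching C6.

Step 5
Reactants: 8 methyl (3S,4Z)-3-hydroxy-5-iodohex-4-enoate
Product: 10 4-tert-butyl 1-methyl (2R)-2-[(1S,2Z)-1-hydroxy-3-iodobut-2-en-1-yl]butanedioate, via dilithium alkoxide enolate 9 (not isolated)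
Conditions: LiN(iPr)2 (2.2 equiv), THF, −78 to −40 °C; then BrCH2CO2tBu, −78 to −30 °C
Reagents that add atoms: tert-butyl bromoacetate, BrCC(=O)OC(C)(C)C
Why: Fráter–Seebach alkylation: the lithium-chelated alkoxide enolate is alkylated on the face away from the C6 side chain, so C7 should form anti to the C6 oxygen, and at these temperatures the vinyl iodide should survive the amide base.

Step 6
Reactants: 10 hydroxy diester
Product: 11 tert-butyl (3S,4S,5Z)-4-hydroxy-3-(hydroxymethyl)-6-iodohept-5-enoate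
Conditions: LiBH4, THF/MeOH, 0 °C
Reagents that add atoms: none
Why: Hydride reduction with LiBH4 is chemoselective for the hydroxyl-activated methyl ester (C8) over the tert-butyl ester.

Step 7
Reactants: 11 diol tert-butyl ester
Product: 12 tert-butyl (3S,4S,5Z)-3-{[tert-butyl(dimethyl)silyl]oxymethyl}-4-hydroxy-6-iodohept-5-enoate
Conditions: TBSCl (1.05 equiv), imidazole, CH2Cl2, −20 to 0 °C
Reagents that add atoms: tert-butyl(chloro)dimethylsilane, CC(C)(C)[Si](C)(C)Cl
Why: Silyl ether formation is far faster at the primary C8 hydroxyl than at the hindered secondary allylic C6 hydroxyl.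

Step 8
Reactants: 12 silyl ether hydroxy ester
Product: 13 (4S,5S)-4-{[tert-butyl(dimethyl)silyl]oxymethyl}-5-[(1Z)-2-iodoprop-1-en-1-yl]oxolan-2-one
Conditions: CSA (cat.), 4 Å sieves, toluene, 50 °C
Reagents that add atoms: none
Why: Acid-catalysed lactonisation of the γ-hydroxy tert-butyl ester closes the γ-lactone by acyl substitution at C12 (5-exo-trig), so C6 keeps its configuration and the anti alkylation product gives the cis C6/C7 lactone, while the dry non-nucleophilic medium should spare the silyl ether.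

Step 9
Reactants: 13 cis lactone
Product: 15 (3R,4R,5S)-4-{[tert-butyl(dimethyl)silyl]oxymethyl}-3-hydroxy-5-[(1Z)-2-iodoprop-1-en-1-yl]oxolan-2-one, via potassium lactone enolate 14 (not isolated)
Conditions: KN(SiMe3)2, THF, −78 °C; then 2-(phenylsulfonyl)-3-phenyloxaziridine, −78 °C
Reagents that add atoms: 2-(phenylsulfonyl)-3-phenyloxaziridine, O=S(=O)(c1ccccc1)N1OC1c1ccccc1
Why: Enolate hydroxylation with an N-sulfonyloxaziridine puts oxygen on C11, expected trans to the C7 substituent, but this configuration is erased in step 11 so either epimer serves.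

Step 10
Reactants: 15 α-hydroxy lactone
Product: 16 (3R,4S,5S)-4-{[tert-butyl(dimethyl)silyl]oxymethyl}-5-[(1Z)-2-iodoprop-1-en-1-yl]-3-(triethylsilyloxy)oxolan-2-one
Conditions: TESCl, imidazole, DMAP (cat.), CH2Cl2, rt
Reagents that add atoms: chlorotriethylsilane, CC[Si](Cl)(CC)CC
Why: Standard silylation of the secondary α-hydroxyl gives the ether that ends as the tertiary TES ether protecting the chlorohydrin oxygen.

Step 11
Reactants: 16 α-silyloxy lactone
Product: 18 (3S,4S,5S)-4-{[tert-butyl(dimethyl)silyl]oxymethyl}-3-(chloromethyl)-5-[(1Z)-2-iodoprop-1-en-1-yl]-3-(triethylsilyloxy)oxolan-2-one, via lithium silyloxy enolate 17 (not isolated)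
Conditions: LiN(iPr)2, THF, −78 °C; then ICH2Cl, DMPU, −78 to −40 °C
Reagents that add atoms: chloroiodomethane, ClCI
Why: Enolate alkylation with chloroiodomethane (iodide is the leaving group): the planar α-silyloxy lactone enolate is attacked on the face opposite the C7 and C6 substituents, which sets the quaternary C11 with CH2Cl trans and the silyloxy group cis to C8.

Step 12
Reactants: 18 fully protected iodide lactone
Product: 19 (3S,4S,5S)-3-(chloromethyl)-4-(hydroxymethyl)-5-[(1Z)-2-iodoprop-1-en-1-yl]-3-(triethylsilyloxy)oxolan-2-one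
Conditions: CSA (cat.), MeOH/CH2Cl2, 0 °C
Reagents that add atoms: none
Why: Acid-catalysed methanolysis removes the primary TBS ether much faster than the hindered tertiary TES ether next to the lactone carbonyl.

Step 13
Reactants: 20 ethynyltrimethylsilane; 21 methyl 2,2-dimethoxypropanoate
Product: 23 4,4-dimethoxy-1-(trimethylsilyl)pent-1-yn-3-one, via lithium acetylide 22 (not isolated)
Conditions: n-BuLi, THF, −78 °C; then 21, −78 °C
Reagents that add atoms: none
Why: Acylation of the lithium acetylide by the α,α-dialkoxy ester should stop at the ynone because the chelated tetrahedral intermediate survives until work-up.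

Step 14
Reactants: 23 ketal ynone
Product: 24 (3S)-4,4-dimethoxy-1-(trimethylsilyl)pent-1-yn-3-ol
Conditions: (R)-2-methyl-CBS-oxazaborolidine, BH3·SMe2, THF, −30 °C
Reagents that add atoms: none
Why: Corey–Bakshi–Shibata reduction: the fully substituted ketal carbon is the large group and the alkyne the small one, so the R catalyst should give the 3S alcohol, which is C1 with the configuration that is inverted later in the oxirane closure.

Step 15
Reactants: 24 propargylic alcohol
Product: 26 1-({[(3S)-4,4-dimethoxypent-1-yn-3-yl]oxy}methyl)-4-methoxybenzene, via silylalkyne PMB ether 25 (not isolated)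
Conditions: NaH, 4-MeOC6H4CH2Cl, Bu4NI (cat.), THF/DMF, 0 °C to rt; then K2CO3, MeOH, rt
Reagents that add atoms: 4-methoxybenzyl chloride, COc1ccc(CCl)cc1
Why: Williamson etherification installs the PMB group that later chelates magnesium at C1–O, and carbonate-catalysed methanolysis removes the alkynyl silane in the same flask.

Step 16
Reactants: 26 ketal alkyne
Product: 27 1-methoxy-4-({[(3S)-2-methoxypent-1-en-4-yn-3-yl]oxy}methyl)benzene
Conditions: TMSOTf, iPr2NEt, CH2Cl2, −20 °C to rt
Reagents that add atoms: none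
Why: Silyl triflate-mediated ionisation of the dimethyl ketal and kinetic deprotonation of the oxocarbenium ion at the unhindered methyl group give the 2-methoxyallyl ether, a masked C10 ketone whose C9 can be brominated later without base.

Step 17
Reactants: 27 enol ether alkyne
Product: 29 tributyl{(3S)-4-methoxy-3-[(4-methoxybenzyl)oxy]pent-4-en-1-yn-1-yl}stannane, via lithium acetylide 28 (not isolated)
Conditions: n-BuLi, THF, −78 °C; then Bu3SnCl, −78 to 0 °C
Reagents that add atoms: tributyltin chloride, CCCC[Sn](Cl)(CCCC)CCCC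
Why: Deprotonation of the terminal alkyne and stannylation of the acetylide give the alkynylstannane needed for a Z-selective hydrometalation.

Step 18
Reactants: 29 alkynylstannane
Product: 31 tributyl{(1Z,3S)-4-methoxy-3-[(4-methoxybenzyl)oxy]penta-1,4-dien-1-yl}stannane, via stannyl zirconocene alkene 30 (not isolated)
Conditions: Cp2Zr(H)Cl, THF, rt; then H2O
Reagents that add atoms: none
Why: Syn hydrozirconation of the alkynylstannane puts zirconium on the tin-bearing carbon and protonolysis with retention gives the Z vinylstannane (C2=C3), the alkyne reacting much faster than the enol ether double bond.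

Step 19
Reactants: 1 but-2-yn-1-ol
Product: 33 (2E)-2-iodobut-2-en-1-ol, via vinylstannane 32 (not isolated)
Conditions: Bu3SnH, PdCl2(PPh3)2 (cat.), THF, rt; then I2, CH2Cl2, 0 °C
Reagents that add atoms: iodine, [I][I]
Why: Palladium-catalysed syn hydrostannation places tin on the carbon next to the CH2OH group and iododestannylation with retention gives the E iodide in which methyl and CH2OH are cis, as in the side-chain ester.

Step 20
Reactants: 33 (2E)-2-iodobut-2-en-1-ol
Product: 34 tert-butyl{[(2E)-2-iodobut-2-en-1-yl]oxy}dimethylsilane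
Conditions: TBSCl, imidazole, CH2Cl2, 0 °C
Reagents that add atoms: tert-butyl(chloro)dimethylsilane, CC(C)(C)[Si](C)(C)Cl
Why: Standard silylation protects the allylic hydroxyl for the lithiation.

Step 21
Reactants: 34 silyl-protected vinyl iodide
Product: 36 (2E)-2-{[tert-butyl(dimethyl)silyl]oxymethyl}but-2-enoic acid, via vinyllithium 35 (not isolated)
Conditions: t-BuLi (2.1 equiv), Et2O, −78 °C; then CO2; then 1 M HCl
Reagents that add atoms: carbon dioxide, O=C=O
Why: Iodine–lithium exchange and carboxylation of the vinyllithium proceed with retention of the alkene geometry.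

Step 22
Reactants: 19 iodide lactone alcohol; 31 Z vinylstannane
Product: 37 (3S,4S,5R)-3-(chloromethyl)-4-(hydroxymethyl)-5-{(1Z,3Z,5S)-6-methoxy-5-[(4-methoxybenzyl)oxy]-2-methylhepta-1,3,6-trien-1-yl}-3-(triethylsilyloxy)oxolan-2-one
Conditions: Pd2(dba)3 (cat.), AsPh3, CuI, NMP, rt
Reagents that add atoms: none
Why: Stille coupling with retention at both alkenyl carbons forms C3–C4 and the 2Z,4Z-diene, and the free hydroxyl, the enol ether and the alkyl chloride are inert to zerovalent palladium.

Step 23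
Reactants: 37 enol ether diene
Product: 38 (3S,4S,5R)-5-{(1Z,3Z,5S)-7-bromo-5-[(4-methoxybenzyl)oxy]-2-methyl-6-oxohepta-1,3-dien-1-yl}-3-(chloromethyl)-4-(hydroxymethyl)-3-(triethylsilyloxy)oxolan-2-one
Conditions: NBS (1.0 equiv), NaHCO3, THF/H2O, −20 to 0 °C
Reagents that add atoms: N-bromosuccinimide, O=C1CCC(=O)N1Br; water, O
Why: Electrophilic bromination of the electron-rich enol ether and hydrolysis of the bromo-oxocarbenium ion unveil the C9 bromomethyl ketone regiospecifically and without base, so C1 is not epimerised and the diene is not touched.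

Step 24
Reactants: 38 bromoketone alcohol
Product: 39 (2R,3S,4S)-2-{(1Z,3Z,5S)-7-bromo-5-[(4-methoxybenzyl)oxy]-2-methyl-6-oxohepta-1,3-dien-1-yl}-4-(chloromethyl)-5-oxo-4-(triethylsilyloxy)oxolane-3-carbaldehyde (seco C9 bromoketone C8 aldehyde)
Conditions: Dess–Martin periodinane, NaHCO3, CH2Cl2, 0 °C
Reagents that add atoms: none
Why: Dess–Martin oxidation under buffered neutral conditions gives the aldehyde without epimerising C7 or eliminating the β-acyloxy group, and 39 is used at once.

Step 25
Reactants: 39 seco C9 bromoketone C8 aldehyde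
Product: 41 ten-membered C8 alcohol C10 ketone (1S 6R 7S 8R 11S), via trivalent samarium enolate 40 (not isolated)
Conditions: SmI2 (2.2 equiv), THF, −78 °C, 0.005 M, slow addition of 39
Reagents that add atoms: none
Why: Two equivalents of SmI2 reduce the C9–Br bond (the first electron cleaves it, the second turns the α-keto radical into the trivalent samarium enolate 40, regiospecifically at C9), and the enolate adds to the C8 aldehyde through a six-membered samarium-bridged chair transition state, forming C8–C9. The closest known reaction type is the SmI2-mediated intramolecular Reformatsky (aldol-type) cyclisation of α-bromoketones onto aldehydes, which is established for medium rings. The ten-membered carbocycle is closed by C–C bond formation in a 10-(enolendo)-exo-trig mode, helped by the cis lactone and the Z,Z-diene, which hold C8 and C9 close. The new C8 stereocentre is controlled by C7: the enolate, delivered from the chain anchored at C6, should attack the aldehyde face opposite the quaternary C11 with the samarium-bound oxygen turned outward towards H-7, which gives 8R. The step needs reduction of the bromide before the aldehyde, the α-alkoxy ketone or the alkyl chloride, and ring closure instead of protonation or oligomerisation; the much faster electron transfer to the α-bromoketone at −78 °C, only a slight excess over two equivalents of SmI2, the absence of any O–H group in 39 and high dilution should secure this.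

Step 26
Reactants: 41 ten-membered aldol; 36 side-chain acid
Product: 43 C8 (2E)-2-{[tert-butyl(dimethyl)silyl]oxymethyl}but-2-enoate of 41, via mixed anhydride 42 (not isolated)
Conditions: 2,4,6-Cl3C6H2COCl, Et3N, THF, rt; then 41, DMAP, toluene, rt
Reagents that add atoms: none
Why: Yamaguchi esterification acylates the hindered secondary C8 alcohol with retention, and the E geometry of the acid is the thermodynamically favoured one so it is not at risk.

Step 27
Reactants: 43 C8 ester C10 ketone
Product: 44 C10 tertiary alcohol (10R) with C1 PMB ether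
Conditions: MeMgBr (3 equiv), Et2O/CH2Cl2, −78 °C
Reagents that add atoms: methylmagnesium bromide, C[Mg]Br
Why: Chelation-controlled Grignard addition: magnesium bridges the C10 carbonyl and the C1 PMB ether oxygen and methyl adds from the side of H-1, opposite C2, which should give 10R (tertiary hydroxyl anti to the C1 oxygen along the ring), while at −78 °C the ketone reacts much faster than the lactone and the side-chain ester.

Step 28
Reactants: 44 tertiary alcohol PMB ether
Product: 45 C1,C10 diol (1S 10R)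
Conditions: DDQ, CH2Cl2/pH 7 buffer, 0 °C
Reagents that add atoms: none
Why: Oxidative cleavage of the PMB ether with DDQ in buffered wet solvent frees the C1 hydroxyl without acid or base.

Step 29
Reactants: 45 C1,C10 diol
Product: 47 bis-silyl ether of the target (1R 10R epoxide), via C1 mesylate 46 (not isolated)
Conditions: (MeSO2)2O, Et3N, CH2Cl2, −40 °C; then DBU, −40 to 0 °C
Reagents that add atoms: none
Why: Selective sulfonylation of the secondary C1 hydroxyl and intramolecular Williamson-type displacement by the tertiary C10 oxygen (3-exo-tet) close the oxirane with inversion at C1 and retention at C10, giving the trans C1–C10 epoxide.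

Step 30
Reactants: 47 bis-silyl ether
Product: 48 target CNP0158457.1
Conditions: HF·pyridine, pyridine, THF, 0 °C to rt
Reagents that add atoms: none
Why: Buffered HF·pyridine removes both silyl ethers, and unlike basic fluoride it cannot close the free chlorohydrin to an epoxide, while the weakly acidic medium should spare the vinyl epoxide.

**Compound list**

1 | but-2-yn-1-ol | CC#CCO | starting material
2 | sodium cyclic vinylalanate of 1 (Al bound to C3 and O, two 2-methoxyethoxy ligands) | CC1=CCO[Al-]1(OCCOC)OCCOC.[Na+] | intermediate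
3 | (2Z)-3-iodobut-2-en-1-ol | C/C(I)=C/CO | intermediate
4 | (2Z)-3-iodobut-2-enal | C/C(I)=C/C=O | intermediate
5 | (1S)-2-hydroxy-1,2,2-triphenylethyl acetate, (S)-HYTRA | CC(=O)O[C@@H](c1ccccc1)C(O)(c1ccccc1)c1ccccc1 | starting material
6 | dilithium enolate alkoxide of 5 | [Li+].[Li+].C=C([O-])O[C@@H](c1ccccc1)C([O-])(c1ccccc1)c1ccccc1 | intermediate
7 | (1S)-2-hydroxy-1,2,2-triphenylethyl (3S,4Z)-3-hydroxy-5-iodohex-4-enoate | C/C(I)=C/[C@@H](O)CC(=O)O[C@@H](c1ccccc1)C(O)(c1ccccc1)c1ccccc1 | intermediate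
8 | methyl (3S,4Z)-3-hydroxy-5-iodohex-4-enoate | C/C(I)=C/[C@@H](O)CC(=O)OC | intermediate
9 | dilithium alkoxide enolate of 8 (chelated, enolate O cis to C6) | [Li+].[Li+].C/C(I)=C/[C@@H]([O-])/C=C(\[O-])OC | intermediate
10 | 4-tert-butyl 1-methyl (2R)-2-[(1S,2Z)-1-hydroxy-3-iodobut-2-en-1-yl]butanedioate | C/C(I)=C/[C@@H](O)[C@@H](CC(=O)OC(C)(C)C)C(=O)OC | intermediate
11 | tert-butyl (3S,4S,5Z)-4-hydroxy-3-(hydroxymethyl)-6-iodohept-5-enoate | C/C(I)=C/[C@@H](O)[C@@H](CC(=O)OC(C)(C)C)CO | intermediate
12 | tert-butyl (3S,4S,5Z)-3-{[tert-butyl(dimethyl)silyl]oxymethyl}-4-hydroxy-6-iodohept-5-enoate | C/C(I)=C/[C@@H](O)[C@@H](CC(=O)OC(C)(C)C)CO[Si](C)(C)C(C)(C)C | intermediate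
13 | (4S,5S)-4-{[tert-butyl(dimethyl)silyl]oxymethyl}-5-[(1Z)-2-iodoprop-1-en-1-yl]oxolan-2-one (cis lactone) | C/C(I)=C/[C@H]1OC(=O)C[C@H]1CO[Si](C)(C)C(C)(C)C | intermediate
14 | potassium enolate of 13 | [K+].C/C(I)=C/[C@H]1OC([O-])=C[C@H]1CO[Si](C)(C)C(C)(C)C | intermediate
15 | (3R,4R,5S)-4-{[tert-butyl(dimethyl)silyl]oxymethyl}-3-hydroxy-5-[(1Z)-2-iodoprop-1-en-1-yl]oxolan-2-one (hydroxyl trans to the C4 substituent) | C/C(I)=C/[C@H]1OC(=O)[C@H](O)[C@H]1CO[Si](C)(C)C(C)(C)C | intermediate
16 | (3R,4S,5S)-4-{[tert-butyl(dimethyl)silyl]oxymethyl}-5-[(1Z)-2-iodoprop-1-en-1-yl]-3-(triethylsilyloxy)oxolan-2-one | C/C(I)=C/[C@H]1OC(=O)[C@H](O[Si](CC)(CC)CC)[C@H]1CO[Si](C)(C)C(C)(C)C | intermediate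
17 | lithium enolate of 16 | [Li+].C/C(I)=C/[C@H]1OC([O-])=C(O[Si](CC)(CC)CC)[C@H]1CO[Si](C)(C)C(C)(C)C | intermediate
18 | (3S,4S,5S)-4-{[tert-butyl(dimethyl)silyl]oxymethyl}-3-(chloromethyl)-5-[(1Z)-2-iodoprop-1-en-1-yl]-3-(triethylsilyloxy)oxolan-2-one | C/C(I)=C/[C@H]1OC(=O)[C@](O[Si](CC)(CC)CC)(CCl)[C@H]1CO[Si](C)(C)C(C)(C)C | intermediate
19 | (3S,4S,5S)-3-(chloromethyl)-4-(hydroxymethyl)-5-[(1Z)-2-iodoprop-1-en-1-yl]-3-(triethylsilyloxy)oxolan-2-one | C/C(I)=C/[C@H]1OC(=O)[C@](O[Si](CC)(CC)CC)(CCl)[C@H]1CO | intermediate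
20 | ethynyltrimethylsilane | C#C[Si](C)(C)C | starting material
21 | methyl 2,2-dimethoxypropanoate | COC(=O)C(C)(OC)OC | starting material
22 | lithium (trimethylsilyl)acetylide | [Li+].[C-]#C[Si](C)(C)C | intermediate
23 | 4,4-dimethoxy-1-(trimethylsilyl)pent-1-yn-3-one | C[Si](C)(C)C#CC(=O)C(C)(OC)OC | intermediate
24 | (3S)-4,4-dimethoxy-1-(trimethylsilyl)pent-1-yn-3-ol | C[Si](C)(C)C#C[C@H](O)C(C)(OC)OC | intermediate
25 | {(3S)-4,4-dimethoxy-3-[(4-methoxybenzyl)oxy]pent-1-yn-1-yl}trimethylsilane | C[Si](C)(C)C#C[C@H](OCc1ccc(OC)cc1)C(C)(OC)OC | intermediate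
26 | 1-({[(3S)-4,4-dimethoxypent-1-yn-3-yl]oxy}methyl)-4-methoxybenzene | C#C[C@H](OCc1ccc(OC)cc1)C(C)(OC)OC | intermediate
27 | 1-methoxy-4-({[(3S)-2-methoxypent-1-en-4-yn-3-yl]oxy}methyl)benzene | C#C[C@H](OCc1ccc(OC)cc1)C(=C)OC | intermediate
28 | lithium acetylide of 27 | [Li+].[C-]#C[C@H](OCc1ccc(OC)cc1)C(=C)OC | intermediate
29 | tributyl{(3S)-4-methoxy-3-[(4-methoxybenzyl)oxy]pent-4-en-1-yn-1-yl}stannane | CCCC[Sn](CCCC)(CCCC)C#C[C@H](OCc1ccc(OC)cc1)C(=C)OC | intermediate
30 | geminal tributylstannyl chlorozirconocenyl alkene from 29 (Sn cis to C1) | CCCC[Sn](CCCC)(CCCC)/C(=C\[C@H](OCc1ccc(OC)cc1)C(=C)OC)[Zr](Cl)(C1C=CC=C1)C1C=CC=C1 | intermediate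
31 | tributyl{(1Z,3S)-4-methoxy-3-[(4-methoxybenzyl)oxy]penta-1,4-dien-1-yl}stannane | CCCC[Sn](CCCC)(CCCC)/C=C\[C@H](OCc1ccc(OC)cc1)C(=C)OC | intermediate
32 | (2E)-2-(tributylstannyl)but-2-en-1-ol | C/C=C(\CO)[Sn](CCCC)(CCCC)CCCC | intermediate
33 | (2E)-2-iodobut-2-en-1-ol | C/C=C(\CO)I | intermediate
34 | tert-butyl{[(2E)-2-iodobut-2-en-1-yl]oxy}dimethylsilane | C/C=C(\CO[Si](C)(C)C(C)(C)C)I | intermediate
35 | 1-{[tert-butyl(dimethyl)silyl]oxy}but-2-en-2-yllithium (methyl cis to CH2O) | C/C=C(\CO[Si](C)(C)C(C)(C)C)[Li] | intermediate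
36 | (2E)-2-{[tert-butyl(dimethyl)silyl]oxymethyl}but-2-enoic acid | C/C=C(\CO[Si](C)(C)C(C)(C)C)C(=O)O | intermediate
37 | (3S,4S,5R)-3-(chloromethyl)-4-(hydroxymethyl)-5-{(1Z,3Z,5S)-6-methoxy-5-[(4-methoxybenzyl)oxy]-2-methylhepta-1,3,6-trien-1-yl}-3-(triethylsilyloxy)oxolan-2-one | C=C(OC)[C@@H](OCc3ccc(OC)cc3)/C=C\C(C)=C/[C@H]1OC(=O)[C@](O[Si](CC)(CC)CC)(CCl)[C@H]1CO | intermediate
38 | (3S,4S,5R)-5-{(1Z,3Z,5S)-7-bromo-5-[(4-methoxybenzyl)oxy]-2-methyl-6-oxohepta-1,3-dien-1-yl}-3-(chloromethyl)-4-(hydroxymethyl)-3-(triethylsilyloxy)oxolan-2-one | BrCC(=O)[C@@H](OCc3ccc(OC)cc3)/C=C\C(C)=C/[C@H]1OC(=O)[C@](O[Si](CC)(CC)CC)(CCl)[C@H]1CO | intermediate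
39 | (2R,3S,4S)-2-{(1Z,3Z,5S)-7-bromo-5-[(4-methoxybenzyl)oxy]-2-methyl-6-oxohepta-1,3-dien-1-yl}-4-(chloromethyl)-5-oxo-4-(triethylsilyloxy)oxolane-3-carbaldehyde (seco C9 bromoketone C8 aldehyde) | BrCC(=O)[C@@H](OCc3ccc(OC)cc3)/C=C\C(C)=C/[C@H]1OC(=O)[C@](O[Si](CC)(CC)CC)(CCl)[C@H]1C=O | intermediate
40 | trivalent samarium enolate of 39 (C9=C10, O–SmI2 on C10) | C=C(O[Sm](I)I)[C@@H](OCc3ccc(OC)cc3)/C=C\C(C)=C/[C@H]1OC(=O)[C@](O[Si](CC)(CC)CC)(CCl)[C@H]1C=O | intermediate
41 | ten-membered aldol (1S,6R,7S,8R,11S): 12,6-lactone cis-fused at C6/C7, C8 hydroxyl, C10 ketone, C1 PMB ether, 2Z,4Z-diene with methyl on C4, C11 bearing OTES and CH2Cl | O[C@@H]1CC(=O)[C@@H](OCc3ccc(OC)cc3)/C=C\C(C)=C/[C@H]2OC(=O)[C@](O[Si](CC)(CC)CC)(CCl)[C@H]21 | intermediate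
42 | mixed anhydride of 36 and 2,4,6-trichlorobenzoic acid | C/C=C(\CO[Si](C)(C)C(C)(C)C)C(=O)OC(=O)c1c(Cl)cc(Cl)cc1Cl | intermediate
43 | C8 ester of 41 with acid 36 (C10 ketone, C1 PMB ether) | C/C=C(\CO[Si](C)(C)C(C)(C)C)C(=O)O[C@@H]1CC(=O)[C@@H](OCc3ccc(OC)cc3)/C=C\C(C)=C/[C@H]2OC(=O)[C@](O[Si](CC)(CC)CC)(CCl)[C@H]21 | intermediate
44 | C10 tertiary alcohol (1S,10R) from methyl addition to 43 | C/C=C(\CO[Si](C)(C)C(C)(C)C)C(=O)O[C@@H]1C[C@@](C)(O)[C@@H](OCc3ccc(OC)cc3)/C=C\C(C)=C/[C@H]2OC(=O)[C@](O[Si](CC)(CC)CC)(CCl)[C@H]21 | intermediate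
45 | C1,C10 diol (1S,10R) | C/C=C(\CO[Si](C)(C)C(C)(C)C)C(=O)O[C@@H]1C[C@@](C)(O)[C@@H](O)/C=C\C(C)=C/[C@H]2OC(=O)[C@](O[Si](CC)(CC)CC)(CCl)[C@H]21 | intermediate
46 | C1 methanesulfonate of 45 | C/C=C(\CO[Si](C)(C)C(C)(C)C)C(=O)O[C@@H]1C[C@@](C)(O)[C@@H](OS(C)(=O)=O)/C=C\C(C)=C/[C@H]2OC(=O)[C@](O[Si](CC)(CC)CC)(CCl)[C@H]21 | intermediate
47 | target protected as C11 triethylsilyl ether and side-chain TBS ether (1R,10R trans epoxide) | C/C=C(\CO[Si](C)(C)C(C)(C)C)C(=O)O[C@@H]1C[C@@]2(C)O[C@@H]2/C=C\C(C)=C/[C@H]2OC(=O)[C@](O[Si](CC)(CC)CC)(CCl)[C@H]21 | intermediate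
48 | CNP0158457.1 (1R,6R,7S,8R,10R,11S) | C/C=C(\CO)C(=O)O[C@@H]1C[C@@]2(C)O[C@@H]2/C=C\C(C)=C/[C@H]2OC(=O)[C@](O)(CCl)[C@H]21 | target

**Step count and risks**

Total: 30 steps. Longest linear sequence: 21 steps (steps 1–12 and 22–30) from but-2-yn-1-ol. Stannane 31 takes six steps (13–18) and acid 36 three steps (19–21).

Step 25 (most likely to fail). The samarium enolate may be protonated or may oligomerise before it reaches the aldehyde, or it may close on the other aldehyde face. The fallback sets out from 19 and 31, forms C8–C9 between the two fragments and closes the ring at C3–C4 instead. Dess–Martin oxidation of 19 gives the iodo aldehyde F1. Mild hydrolysis of the enol ether of 31 (PPTS, wet acetone) gives the stannyl methyl ketone F2. The kinetic boron enolate of F2 ((c-C6H11)2BCl, Et3N, Et2O, −78 °C, enolisation at the methyl group) adds to F1; under Felkin–Anh control, anti to C11, this should give mainly the open-chain 8S aldol F3. Intramolecular Stille coupling of F3 (Pd2(dba)3, AsPh3, CuI, NMP, high dilution) closes the ten-membered ring to the 8-epi alcohol F4. Mitsunobu esterification of F4 with acid 36 (PPh3, DIAD) inverts C8 and comes back to the route at 43.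

Step 27. Enolisation towards C9 followed by loss of the C8 carboxylate may compete with addition, or methyl may add through a non-chelated rotamer and give the C10 epimer. The fallback sets out from 41 and changes the order, so that neither a β-acyloxy ketone nor the side-chain ester is present when the methyl group is added. Silylation of 41 (TESOTf, 2,6-lutidine) gives the C8 triethylsilyl ether F5. MeMgBr after pre-complexation with MgBr2·OEt2 gives the tertiary alcohol F6. PPTS in MeOH removes the secondary triethylsilyl group and leaves the tertiary one, giving the C8,C10 diol F7. Yamaguchi acylation of the secondary C8 hydroxyl of F7 with 36 comes back to the route at 44.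

Step 29. The dienylic mesylate may ionise before the tertiary alkoxide attacks, with loss of configuration at C1 or allylic transposition. The fallback sets out from 45 and closes the oxirane by Mitsunobu cyclodehydration (PPh3, DIAD, toluene). The C1 oxygen is then activated as an oxyphosphonium ion only next to the C10 oxygen and is displaced at once with inversion. It comes back to the route at 47 and makes no new isolated compound.

**Further compounds**

F1 | step 25 | (2S,3S,4S)-4-(chloromethyl)-2-[(1Z)-2-iodoprop-1-en-1-yl]-5-oxo-4-(triethylsilyloxy)oxolane-3-carbaldehyde | C/C(I)=C/[C@H]1OC(=O)[C@](O[Si](CC)(CC)CC)(CCl)[C@H]1C=O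
F2 | step 25 | (3S,4Z)-3-[(4-methoxybenzyl)oxy]-5-(tributylstannyl)pent-4-en-2-one | CC(=O)[C@@H](OCc1ccc(OC)cc1)/C=C\[Sn](CCCC)(CCCC)CCCC
F3 | step 25 | open-chain 8S aldol of F1 and F2 (C8–C9 formed, Z vinyl iodide and Z vinylstannane termini) | C/C(I)=C/[C@H]1OC(=O)[C@](O[Si](CC)(CC)CC)(CCl)[C@H]1[C@@H](O)CC(=O)[C@@H](OCc2ccc(OC)cc2)/C=C\[Sn](CCCC)(CCCC)CCCC
F4 | step 25 | 8-epi-41 (8S alcohol) | O[C@H]1CC(=O)[C@@H](OCc3ccc(OC)cc3)/C=C\C(C)=C/[C@H]2OC(=O)[C@](O[Si](CC)(CC)CC)(CCl)[C@H]21
F5 | step 27 | C8 triethylsilyl ether of 41 | CC[Si](CC)(CC)O[C@@H]1CC(=O)[C@@H](OCc3ccc(OC)cc3)/C=C\C(C)=C/[C@H]2OC(=O)[C@](O[Si](CC)(CC)CC)(CCl)[C@H]21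
F6 | step 27 | C10 tertiary alcohol (10R) from F5 | CC[Si](CC)(CC)O[C@@H]1C[C@@](C)(O)[C@@H](OCc3ccc(OC)cc3)/C=C\C(C)=C/[C@H]2OC(=O)[C@](O[Si](CC)(CC)CC)(CCl)[C@H]21
F7 | step 27 | C8,C10 diol with C1 PMB ether and C11 triethylsilyl ether | O[C@@H]1C[C@@](C)(O)[C@@H](OCc3ccc(OC)cc3)/C=C\C(C)=C/[C@H]2OC(=O)[C@](O[Si](CC)(CC)CC)(CCl)[C@H]21
F0 | step 29 | none | none
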